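Assumption: the target is drawn as the free hydrogen sulfate; the sulfate is carried as its potassium salt and protonated only in the last operation, because aryl hydrogen sulfates lose SO3 under acid.

## The problem

Ombuin 3-O-sulfate is a flavone: benzo ring A (C4a to C8a) fused to pyranone ring C (O1, C2, C3, C4), with aryl ring B on C2. It has no stereocentre. Its seven carbon-bound oxygens are in five states: ring ether O1, the C4 carbonyl, methyl ethers at C7 and C4', free phenols at C5 and C3', and the enolic O3 as a hydrogen sulfate. At the moment of sulfation O3 must be the only hydroxyl that reacts. The sulfate monoester is the fragile group: it is lost under acid, excludes Lewis-acid ether cleavage, and makes the compound a salt that cannot be purified on silica, so it must come late and be followed only by neutral operations. Ring A is a phloroglucinol in which only the oxygen para to C4a (at C7) is methylated; acylation of 5-methoxyresorcinol does not control this, and oxidative closure of a chalcone is diverted by an oxygen at C6'.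

The feature that opens the route is the oxygenation pattern. C8a, C7 and C5 of ring A carry oxygen on alternate carbons and C4a carries the C4 carbonyl, which is the pattern of a Claisen-folded tetraketide. Continued through C4, C3 (one extra oxygen) and C2, the whole backbone C8a to C2 is one poly-β-carbonyl chain. The 2,6-dihydroxy-4-methoxyphenyl ketone that such a fold gives has a local twofold axis through C4a and C7, so either hydroxyl can become O1 and the other is left as the free 5-OH.

## Retrosynthesis

**13 to 10 (through 12 and 11).** Bonds cut: S–O3 and O3'–CH2Ph. The sulfate goes on last but one and only a neutral hydrogenolysis follows. Sulfating free ombuin instead would let the guaiacol-type 3'-OH compete with O3. Precursor 10 is a neutral flavonol that can be crystallised or chromatographed. The forward steps must transfer SO3 to O3 alone (5-OH is held by its hydrogen bond to the C4 carbonyl, O3' is benzylated) and remove benzyl without reducing the pyranone or losing the sulfate.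

**10 to 6 (through 9, 8 and 7).** Bonds cut: O1–C2 (ring C), C4a–C8a (ring A) and C2–C3, the last replaced by an ester link from O3 to the future C2. Cutting ring C alone keeps ring A as a bought phloroglucinol ketone that must be functionalised next to free phenols. Cutting C4a–C8a as well turns the backbone into one chain in which every oxygen is already in its final state: the 7-methyl ether is the enol ether of a 4-methoxy-2-pyrone, C8a and C5 are its lactone, and the ring B carbon is an ester on O3. Precursor 6 contains neither ring A nor ring C; product 10 contains both. The forward reaction must complete the O-to-C acyl shift before any alkoxide is present, fold in the Claisen and not the aldol mode, and dehydrate.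

**6 to 5 (from 4) and 3.** Bond cut: C4–C4a. A cut at C3–C4 would need an α-oxy carbanion next to an ester; this cut uses the known 6-methyl anion of commercial pyrone 4 and an N-methoxy-N-methylamide that stops at the ketone. Fragment 3 holds ring B, C2, O3, C3 and C4. The forward step must attack the amide carbonyl and not the aroyl ester.

**3 to 1 and 2.** Bond cut: C3–O3. The carboxylate oxygen of commercial acid 1 becomes O3 of the target and its carboxyl carbon becomes C2; commercial chloroamide 2 supplies C3 and C4. The forward step is a plain SN2 esterification.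

## Roads not taken

**Alternative 1:** chalcone oxidation, the route most chemists would draw first. Cut: the C2=C3 bond back to an aldol, then O1–C2 and C3–O3 by oxidative closure. Forward: Claisen–Schmidt condensation of methyl ketone 1-[2-hydroxy-4-methoxy-6-(methoxymethoxy)phenyl]ethan-1-one A1 with 3-(benzyloxy)-4-methoxybenzaldehyde A2 to chalcone A3; Algar–Flynn–Oyamada oxidation (H2O2, NaOH) to the 5-O-methoxymethyl flavonol A4; acid removal of the acetal to 10. The chosen plan is better for three reasons:
- An oxygen at C6' steers opening of the chalcone epoxide to the α-carbon (five-membered, aurone-type closure) in competition with the six-membered one.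
- If the 6'-OH is left free, the chalcone closes to the flavanone under the basic conditions.
- The protecting group this forces must be removed with acid before sulfation, giving four operations to 10 against three, with the oxidation the weak one.

**Alternative 2:** three-component carbonylative assembly. Cut: C4–C4a, C4–C3 and O1–C2. Forward key step: PdCl2(PPh3)2/CuI-catalysed carbonylative Sonogashira coupling of 2-iodo-5-methoxybenzene-1,3-diol A5, carbon monoxide and 2-(benzyloxy)-4-ethynyl-1-methoxybenzene A6, with 6-endo closure to the flavone A7. The symmetry of A5 would give one chromone with free 5-OH. The chosen plan is better because C3 arrives as C–H. Making it C–O needs 5-O protection, epoxidation of C2=C3 with dimethyldioxirane and deprotection before 10 is reached. Mono-iodination of 5-methoxyresorcinol between its hydroxyls is not assured. The route would run to seven or eight steps, whereas the chosen chain carries O3 from step 1.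

**Alternative 3:** ester-bridge acyl transfer with ring A bought. Cut: C2–C3 only. Forward: 1-(2,6-dihydroxy-4-methoxyphenyl)ethan-1-one A8 is halogenated at the methyl group and esterified with 1 to 2-(2,6-dihydroxy-4-methoxyphenyl)-2-oxoethyl 3-(benzyloxy)-4-methoxybenzoate A9; base then causes the O-to-C aroyl shift and cyclodehydration to 10. The chosen plan is better because in A8 the ring carbons C3 and C5 are more nucleophilic than the enol, and an ortho-phenoxide closes on the α-halo ketone to a benzofuran-3-one. Both phenols would need protection and removal, adding two steps. The chosen route reaches the same hydroxy-diketone (9) without an α-halo ketone, because ring A is formed after the C4–C4a bond, and the 7-methyl ether is set by construction.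

Key step: step 3

## Route

Step 1
Reactants: 1 3-(benzyloxy)-4-methoxybenzoic acid; 2 2-chloro-N-methoxy-N-methylacetamide
Product: 3 2-[methoxy(methyl)amino]-2-oxoethyl 3-(benzyloxy)-4-methoxybenzoate
Conditions: K2CO3, NaI (cat.), DMF, 50 °C
Reagents that add atoms: none
Why: SN2 alkylation of the potassium carboxylate by the α-chloroamide with iodide catalysis; the attacking carboxylate oxygen becomes O3 of the target and no other nucleophile is present.

Step 2
Reactants: 4 4-methoxy-6-methyl-2H-pyran-2-one; 3 2-[methoxy(methyl)amino]-2-oxoethyl 3-(benzyloxy)-4-methoxybenzoate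
Product: 6 3-(4-methoxy-2-oxo-2H-pyran-6-yl)-2-oxopropyl 3-(benzyloxy)-4-methoxybenzoate, via 6-(lithiomethyl)-4-methoxy-2H-pyran-2-one 5 (not isolated)
Conditions: LiN(i-Pr)2 (1.1 equiv), THF, −78 °C; then 3, −78 to −30 °C; 1 M HCl
Reagents that add atoms: none
Why: Kinetic deprotonation of 4 takes the 6-methyl group (vinylogous ester enolate 5), and its addition to the N-methoxy-N-methylamide gives a chelated tetrahedral adduct that holds until the acidic quench (Weinreb ketone synthesis), so the new ketone never meets the enolate; the amide carbonyl, activated by the α-acyloxy group, should react in preference to the conjugated, electron-rich aroyl ester.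

Step 3
Reactants: 6 3-(4-methoxy-2-oxo-2H-pyran-6-yl)-2-oxopropyl 3-(benzyloxy)-4-methoxybenzoate
Product: 10 2-[3-(benzyloxy)-4-methoxyphenyl]-3,5-dihydroxy-7-methoxy-4H-chromen-4-one (3'-O-benzylombuin), via hydroxy-diketone pyrone 7 (not isolated), via ring-opened methyl ester 8 (not isolated), via aryl hydroxy-diketone 9 (not isolated)
Conditions: LiN(i-Pr)2 (3.3 equiv), THF, −78 °C, Ar (6 added to the base); then KOCH3 (6 equiv), dry MeOH, 0 to 45 °C; then AcOH, 60 °C
Reagents that add atoms: none
Why: Adding 6 to excess LiN(i-Pr)2 forms the dienolate and then the carbanion at the OCH2 carbon, which adds to the aroyl carbonyl and reopens to the C-aroyl alkoxide (Chan rearrangement of an α-acyloxy ketone), making the C2–C3 bond and giving 7 as its enediolate before any alkoxide nucleophile is present. KOCH3 in dry methanol then opens the pyrone at its lactone carbonyl to methyl ester 8, in which the former ring double bond holds the ester carbon and the keto chain cis. The carbanion at C6 of 8 (the future C4a, flanked by two carbonyls) attacks the ester (Claisen condensation, 6-exo-trig), methoxide leaves and enolisation aromatises ring A to give 9; this is the chalcone-synthase mode of folding, and the closest laboratory precedent is the base-induced recyclisation of 6-(2-oxoalkyl)-4-methoxy-2-pyrones to 2,6-dihydroxy-4-methoxyphenyl ketones. On acidification either ortho-hydroxyl of 9 adds to the aroyl carbonyl (6-exo-trig hemiketal) and water is lost through the oxocarbenium ion stabilised by O1 and the 4'-methoxyphenyl ring, closing ring C as in flavonol syntheses through o-hydroxyphenyl α-hydroxy-β-diketones. The step needs the acyl shift to go to the future C3 and not C4a, which the dianion secures because its last-formed, least stabilised carbanion reacts first at −78 °C. It also needs Claisen and not aldol closure, which is secured by an ester terminus with a potassium counter-ion, by the enol ether that removes C2 and C3 of 8 as nucleophile and electrophile, and by the fact that the other ionised carbon (C8 of 8) has no six-membered partner. The direction of ring C closure needs no control because the two hydroxyls of 9 are equivalent. No stereocentre is formed: the carbinol carbon of 7 to 9 is racemic and becomes the sp2 carbon C3.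

Step 4
Reactants: 10 2-[3-(benzyloxy)-4-methoxyphenyl]-3,5-dihydroxy-7-methoxy-4H-chromen-4-one
Product: 11 potassium 2-[3-(benzyloxy)-4-methoxyphenyl]-5-hydroxy-7-methoxy-4-oxo-4H-chromen-3-yl sulfate
Conditions: SO3·pyridine (3 equiv), pyridine, 25 to 45 °C; then KHCO3, H2O, 0 °C
Reagents that add atoms: sulfur trioxide–pyridine complex, [O-]S(=O)(=O)[n+]1ccccc1; potassium hydrogencarbonate, [K+].OC([O-])=O
Why: O-sulfation of the enolic 3-OH by the SO3–amine complex; the 5-OH is locked in a six-membered hydrogen bond to the C4 carbonyl and is expected not to react in pyridine, and O3' is benzylated, so O3 is the only hydroxyl offered.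

Step 5
Reactants: 11 potassium 2-[3-(benzyloxy)-4-methoxyphenyl]-5-hydroxy-7-methoxy-4-oxo-4H-chromen-3-yl sulfate
Product: 13 ombuin 3-O-sulfate (5-hydroxy-2-(3-hydroxy-4-methoxyphenyl)-7-methoxy-4-oxo-4H-chromen-3-yl hydrogen sulfate), via potassium ombuin 3-O-sulfate 12 (not isolated)
Conditions: H2 (1 atm), Pd/C, MeOH–H2O, 25 °C; filter; then HCl (1.0 equiv), H2O, 0 °C; reversed-phase desalting, freeze-drying
Reagents that add atoms: none
Why: Hydrogenolysis of the benzyl ether over Pd/C is neutral and should leave the aryl sulfate salt, the C2=C3 bond of the pyranone and both methyl ethers untouched; one equivalent of cold aqueous HCl then gives the free hydrogen sulfate, which is separated from KCl on reversed-phase silica.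

## Compound list

1 | 3-(benzyloxy)-4-methoxybenzoic acid | COc1ccc(C(=O)O)cc1OCc1ccccc1 | starting material
2 | 2-chloro-N-methoxy-N-methylacetamide | CON(C)C(=O)CCl | starting material
3 | 2-[methoxy(methyl)amino]-2-oxoethyl 3-(benzyloxy)-4-methoxybenzoate | CON(C)C(=O)COC(=O)c1ccc(OC)c(OCc2ccccc2)c1 | intermediate
4 | 4-methoxy-6-methyl-2H-pyran-2-one | COc1cc(C)oc(=O)c1 | starting material
5 | 6-(lithiomethyl)-4-methoxy-2H-pyran-2-one | [Li]Cc1cc(OC)cc(=O)o1 | intermediate
6 | 3-(4-methoxy-2-oxo-2H-pyran-6-yl)-2-oxopropyl 3-(benzyloxy)-4-methoxybenzoate | COc1cc(CC(=O)COC(=O)c2ccc(OC)c(OCc3ccccc3)c2)oc(=O)c1 | intermediate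
7 | 6-{4-[3-(benzyloxy)-4-methoxyphenyl]-3-hydroxy-2,4-dioxobutyl}-4-methoxy-2H-pyran-2-one (racemic) | COc1cc(CC(=O)C(O)C(=O)c2ccc(OC)c(OCc3ccccc3)c2)oc(=O)c1 | intermediate
8 | methyl (2E)-9-[3-(benzyloxy)-4-methoxyphenyl]-8-hydroxy-3-methoxy-5,7,9-trioxonon-2-enoate (racemic) | COC(=O)/C=C(\CC(=O)CC(=O)C(O)C(=O)c1ccc(OC)c(OCc2ccccc2)c1)OC | intermediate
9 | 1-[3-(benzyloxy)-4-methoxyphenyl]-3-(2,6-dihydroxy-4-methoxyphenyl)-2-hydroxypropane-1,3-dione (racemic) | COc1cc(O)c(C(=O)C(O)C(=O)c2ccc(OC)c(OCc3ccccc3)c2)c(O)c1 | intermediate
10 | 2-[3-(benzyloxy)-4-methoxyphenyl]-3,5-dihydroxy-7-methoxy-4H-chromen-4-one (3'-O-benzylombuin) | COc1cc(O)c2c(=O)c(O)c(-c3ccc(OC)c(OCc4ccccc4)c3)oc2c1 | intermediate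
11 | potassium 2-[3-(benzyloxy)-4-methoxyphenyl]-5-hydroxy-7-methoxy-4-oxo-4H-chromen-3-yl sulfate | COc1cc(O)c2c(=O)c(OS(=O)(=O)[O-])c(-c3ccc(OC)c(OCc4ccccc4)c3)oc2c1.[K+] | intermediate
12 | potassium 5-hydroxy-2-(3-hydroxy-4-methoxyphenyl)-7-methoxy-4-oxo-4H-chromen-3-yl sulfate | COc1cc(O)c2c(=O)c(OS(=O)(=O)[O-])c(-c3ccc(OC)c(O)c3)oc2c1.[K+] | intermediate
13 | ombuin 3-O-sulfate (5-hydroxy-2-(3-hydroxy-4-methoxyphenyl)-7-methoxy-4-oxo-4H-chromen-3-yl hydrogen sulfate) | COc1cc(O)c2c(=O)c(OS(=O)(=O)O)c(-c3ccc(OC)c(O)c3)oc2c1 | target

## Step count and risk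

Total steps: 5. Longest linear sequence: 5 steps (1 to 3 to 6 to 10 to 11 to 13); pyrone 4 enters at step 2.

**Step 3 (key step).** Several processes may defeat it:
- methanolysis of the aroyl ester if the acyl shift is incomplete when methoxide is added;
- folding of 8 in the aldol (resorcylate) mode, or a pyrone that does not open while it carries the enolate chain;
- retro-Claisen cleavage of the hydroxy-diketone in methoxide;
- 1,3-elimination of the aroyloxy group from the mono-enolate;
- oxygenolysis of the flavonolate if air enters.

Fallback, with ring A folding and acyl transfer uncoupled and every reaction of known type: 5, made from 4 as in step 2, is acylated with purchased 2-[(tert-butyldimethylsilyl)oxy]-N-methoxy-N-methylacetamide to give 6-{3-[(tert-butyldimethylsilyl)oxy]-2-oxopropyl}-4-methoxy-2H-pyran-2-one F2. KOCH3 in methanol folds it, and methanolic HCl on work-up removes the silyl group, to give 1-(2,6-dihydroxy-4-methoxyphenyl)-2-hydroxyethan-1-one F3. All three hydroxyls are acylated in pyridine with 3-(benzyloxy)-4-methoxybenzoyl chloride F4 (from 1 and oxalyl chloride) to give 2-[2,6-bis({[3-(benzyloxy)-4-methoxyphenyl]carbonyl}oxy)-4-methoxyphenyl]-2-oxoethyl 3-(benzyloxy)-4-methoxybenzoate F5. K2CO3 in pyridine at 80 °C brings about the Baker–Venkataraman-type acyl transfer and ring closure, and K2CO3 in methanol removes the remaining aryl esters to give 10. The fallback sets out from 4 (through 5) and 1 and returns at 10.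

**Step 2.** What may go wrong: attack of the dienolate at the aroyl ester carbonyl, or proton transfer from the acidic OCH2 group of 3 followed by its own acyl shift. Fallback, with the two carbonyl groups introduced one at a time: 5 is acylated with chloroamide 2 itself (Weinreb ketone synthesis) to give 6-(3-chloro-2-oxopropyl)-4-methoxy-2H-pyran-2-one F1, and the chloride is displaced by the potassium salt of 1 (K2CO3, acetone, 25 °C; phenacyl-type ester formation) to give 6. The fallback sets out from 4 (with 2 and 1) and returns at 6.

**Step 4.** What may go wrong: incomplete sulfation of the hydrogen-bonded 3-OH, partial sulfation of 5-OH if the reaction is forced, and loss of the sulfate while the salt is isolated. Fallback, with the sulfate introduced as a neutral protected diester: 10 with 2,2,2-trichloroethyl chlorosulfate, NEt3 and 4-(dimethylamino)pyridine in THF gives 2-[3-(benzyloxy)-4-methoxyphenyl]-5-hydroxy-7-methoxy-4-oxo-4H-chromen-3-yl 2,2,2-trichloroethyl sulfate F6, which can be purified on silica. Zn and HCO2NH4 in methanol then remove the trichloroethyl group, and work-up with KHCO3 gives 11. The fallback sets out from 10 and returns at 11.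

**Step 5.** What may go wrong: inhibition of the catalyst by the sulfate salt, and acid-catalysed loss of the sulfate during protonation and concentration. Fallback, with the last two steps in reverse order: hydrogenolysis of 10 (H2, Pd/C) gives ombuin F7. Sulfation with Bu4N·HSO4 and N,N'-dicyclohexylcarbodiimide in pyridine at 4 °C, which should take the most acidic hydroxyl (3-OH) first, is expected to give tetrabutylammonium 5-hydroxy-2-(3-hydroxy-4-methoxyphenyl)-7-methoxy-4-oxo-4H-chromen-3-yl sulfate F8. Exchange with KOAc in methanol gives 12, which is protonated as in step 5. The fallback sets out from 10 and returns at 12. If the free acid cannot be concentrated without loss, the compound is kept as 12 and protonated in solution before use.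

## Further compounds

F1 | step 2 | 6-(3-chloro-2-oxopropyl)-4-methoxy-2H-pyran-2-one | COc1cc(CC(=O)CCl)oc(=O)c1
F2 | step 3 | 6-{3-[(tert-butyldimethylsilyl)oxy]-2-oxopropyl}-4-methoxy-2H-pyran-2-one | COc1cc(CC(=O)CO[Si](C)(C)C(C)(C)C)oc(=O)c1
F3 | step 3 | 1-(2,6-dihydroxy-4-methoxyphenyl)-2-hydroxyethan-1-one | COc1cc(O)c(C(=O)CO)c(O)c1
F4 | step 3 | 3-(benzyloxy)-4-methoxybenzoyl chloride | COc1ccc(C(=O)Cl)cc1OCc1ccccc1
F5 | step 3 | 2-[2,6-bis({[3-(benzyloxy)-4-methoxyphenyl]carbonyl}oxy)-4-methoxyphenyl]-2-oxoethyl 3-(benzyloxy)-4-methoxybenzoate | COc1cc(OC(=O)c2ccc(OC)c(OCc3ccccc3)c2)c(C(=O)COC(=O)c2ccc(OC)c(OCc3ccccc3)c2)c(OC(=O)c2ccc(OC)c(OCc3ccccc3)c2)c1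
F6 | step 4 | 2-[3-(benzyloxy)-4-methoxyphenyl]-5-hydroxy-7-methoxy-4-oxo-4H-chromen-3-yl 2,2,2-trichloroethyl sulfate | COc1cc(O)c2c(=O)c(OS(=O)(=O)OCC(Cl)(Cl)Cl)c(-c3ccc(OC)c(OCc4ccccc4)c3)oc2c1
F7 | step 5 | ombuin (3,5-dihydroxy-2-(3-hydroxy-4-methoxyphenyl)-7-methoxy-4H-chromen-4-one) | COc1cc(O)c2c(=O)c(O)c(-c3ccc(OC)c(O)c3)oc2c1
F8 | step 5 | tetrabutylammonium 5-hydroxy-2-(3-hydroxy-4-methoxyphenyl)-7-methoxy-4-oxo-4H-chromen-3-yl sulfate | COc1cc(O)c2c(=O)c(OS(=O)(=O)[O-])c(-c3ccc(OC)c(O)c3)oc2c1.CCCC[N+](CCCC)(CCCC)CCCC
A1 | alternative 1 | 1-[2-hydroxy-4-methoxy-6-(methoxymethoxy)phenyl]ethan-1-one | CC(=O)c1c(O)cc(OC)cc1OCOC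
A2 | alternative 1 | 3-(benzyloxy)-4-methoxybenzaldehyde | COc1ccc(C=O)cc1OCc1ccccc1
A3 | alternative 1 | (2E)-3-[3-(benzyloxy)-4-methoxyphenyl]-1-[2-hydroxy-4-methoxy-6-(methoxymethoxy)phenyl]prop-2-en-1-one | COCOc1cc(OC)cc(O)c1C(=O)/C=C/c1ccc(OC)c(OCc2ccccc2)c1
A4 | alternative 1 | 2-[3-(benzyloxy)-4-methoxyphenyl]-3-hydroxy-7-methoxy-5-(methoxymethoxy)-4H-chromen-4-one | COCOc1cc(OC)cc2oc(-c3ccc(OC)c(OCc4ccccc4)c3)c(O)c(=O)c12
A5 | alternative 2 | 2-iodo-5-methoxybenzene-1,3-diol | COc1cc(O)c(I)c(O)c1
A6 | alternative 2 | 2-(benzyloxy)-4-ethynyl-1-methoxybenzene | COc1ccc(C#C)cc1OCc1ccccc1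
A7 | alternative 2 | 2-[3-(benzyloxy)-4-methoxyphenyl]-5-hydroxy-7-methoxy-4H-chromen-4-one | COc1cc(O)c2c(=O)cc(-c3ccc(OC)c(OCc4ccccc4)c3)oc2c1
A8 | alternative 3 | 1-(2,6-dihydroxy-4-methoxyphenyl)ethan-1-one | CC(=O)c1c(O)cc(OC)cc1O
A9 | alternative 3 | 2-(2,6-dihydroxy-4-methoxyphenyl)-2-oxoethyl 3-(benzyloxy)-4-methoxybenzoate | COc1cc(O)c(C(=O)COC(=O)c2ccc(OC)c(OCc3ccccc3)c2)c(O)c1
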